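**Plan**
- Retrosynthetic cuts, in order: the silyl ether on the C13 oxygen; the C8 carbinol (back to the 8,17-epoxide, the C8=C17 methylene and the C8 ketone); the C4–C5 bond of ring A; the C9–C11 bond (enolate alkylation); the C10–C1 bond (conjugate addition).
- Forward: ring B is built first from 3-methylcyclohexenone (C10, then the C6=C7 enone, then the C9 chain). The C3=C4 alkene of the C10 chain is turned into an enantiopure vic-dibromide, ring A is closed last, and the C8 carbinol and deprotection follow.
- Enabling feature: in ring A the C3–Br and C4–C5 bonds lie anti across C3–C4, the signature of bromonium opening. In ring B, C5 is the γ-carbon of the C8 carbonyl, so a C8 dienol ether makes C5 nucleophilic with no extra activating group to remove.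
- Stereochemistry: C10 from asymmetric conjugate addition; C3 from Shi epoxidation followed by one inversion; C5 and C9 by equilibration of the enone; C8 by epoxidation anti to C20; C13 from (R)-linalool.

Key step: step 10

Remark: positions are cited in labdane numbering (C1–C10 decalin carbons, C11–C16 side chain, C17 on C8, C18/C19 on C4, C20 on C10). Compounds 14–17 are carried as mixtures of C9 epimers that converge in step 10. LDA is used as a commercial solution.

**Route**

Step 1
Reactants: 1 3-methylcyclohex-2-en-1-one; 2 5-bromo-2-methylpent-2-ene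
Product: 5 (S)-3-methyl-3-(4-methylpent-3-en-1-yl)cyclohexan-1-one, via Grignard reagent 3 (not isolated), via magnesium enolate 4 (not isolated)
Conditions: 2, Mg, Et2O, rt; then 1, Cu(OTf)2 (cat.), chiral imidazolinium-derived NHC (cat., enantiomer giving S), Et2O, 0 °C; aq. NH4Cl
Reagents that add atoms: none
Why: Copper–NHC-catalysed asymmetric conjugate addition of a Grignard reagent to a β-methylcyclohexenone is an established route to all-carbon quaternary centres, and the ligand-controlled enone face sets C10.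

Step 2
Reactants: 5 (S)-3-methyl-3-(4-methylpent-3-en-1-yl)cyclohexan-1-one
Product: 7 (R)-5-methyl-5-(4-methylpent-3-en-1-yl)cyclohex-2-en-1-one, via silyl enol ether 6 (not isolated)
Conditions: LDA, TMSCl, THF, −78 °C; then Pd(OAc)2, MeCN, rt
Reagents that add atoms: none
Why: Kinetic deprotonation should occur at the CH2 remote from the quaternary carbon, and Saegusa–Ito oxidation of that silyl enol ether gives the C6=C7 enone, leaving C5 as the γ-position and C9 as the only α′-position.

Step 3
Reactants: 8 (R)-linalool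
Product: 9 (R)-tert-butyl[(3,7-dimethylocta-1,6-dien-3-yl)oxy]dimethylsilane
Conditions: TBSOTf, 2,6-lutidine, CH2Cl2, 0 °C
Reagents that add atoms: tert-butyldimethylsilyl trifluoromethanesulfonate (TBSOTf), CC(C)(C)[Si](C)(C)OS(=O)(=O)C(F)(F)F
Why: Silyl triflate silylation of a tertiary alcohol protects the C13 carbinol, whose configuration is taken unchanged from the chiral pool.

Step 4
Reactants: 9 (R)-tert-butyl[(3,7-dimethylocta-1,6-dien-3-yl)oxy]dimethylsilane
Product: 11 (R)-4-[(tert-butyldimethylsilyl)oxy]-4-methylhex-5-enoic acid, via aldehyde 10 (not isolated)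
Conditions: O3, CH2Cl2, −78 °C (indicator end point), PPh3; then NaClO2, NaH2PO4, 2-methylbut-2-ene, t-BuOH/H2O, 0 °C to rt
Reagents that add atoms: ozone, [O-][O+]=O; sodium chlorite, [Na+].[O-]Cl=O
Why: Ozone should cleave the electron-rich trisubstituted alkene in preference to the hindered, oxygen-deactivated vinyl group, and Pinnick oxidation takes the aldehyde to the acid without touching C13.

Step 5
Reactants: 11 (R)-4-[(tert-butyldimethylsilyl)oxy]-4-methylhex-5-enoic acid
Product: 12 (R)-tert-butyl[(5-iodo-3-methylpent-1-en-3-yl)oxy]dimethylsilane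
Conditions: PhI(OAc)2, I2, cyclohexane, hν (tungsten lamp), reflux
Reagents that add atoms: iodine, II
Why: Suárez iododecarboxylation (acyl hypoiodite, radical decarboxylation, iodine transfer) removes one carbon and gives the primary iodide that carries C11–C16.

Step 6
Reactants: 7 (R)-5-methyl-5-(4-methylpent-3-en-1-yl)cyclohex-2-en-1-one; 12 (R)-tert-butyl[(5-iodo-3-methylpent-1-en-3-yl)oxy]dimethylsilane
Product: 14 (5R)-6-{(3R)-3-[(tert-butyldimethylsilyl)oxy]-3-methylpent-4-en-1-yl}-5-methyl-5-(4-methylpent-3-en-1-yl)cyclohex-2-en-1-one (both C6 epimers), via lithium dienolate 13 (not isolated)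
Conditions: LDA, THF, −78 °C; then 12, DMPU, −78 to −20 °C
Reagents that add atoms: none
Why: Kinetic α′-enolate alkylation of a cyclohexenone forms the C9–C11 bond; the configuration at C9 is not controlled here and is settled thermodynamically in step 10.

Step 7
Reactants: 14 (5R)-6-{(3R)-3-[(tert-butyldimethylsilyl)oxy]-3-methylpent-4-en-1-yl}-5-methyl-5-(4-methylpent-3-en-1-yl)cyclohex-2-en-1-one
Product: 15 (5R)-6-{(3R)-3-[(tert-butyldimethylsilyl)oxy]-3-methylpent-4-en-1-yl}-5-{2-[(2S)-3,3-dimethyloxiran-2-yl]ethyl}-5-methylcyclohex-2-en-1-one (C6 epimers)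
Conditions: L-fructose-derived Shi ketone (cat., the enantiomer that gives the S epoxide), Oxone, K2CO3, Bu4NHSO4 (cat.), MeCN/dimethoxymethane/aq. borate buffer, 0 °C
Reagents that add atoms: potassium peroxymonosulfate (Oxone), [K+].[O-]S(=O)(=O)OO
Why: In the Shi epoxidation the chiral dioxirane should attack the electron-rich trisubstituted alkene much faster than the enone or the hindered vinyl group, and the ketone enantiomer fixes the (S) configuration at C3.

Step 8
Reactants: 15 (the S epoxide)
Product: 16 (5R)-6-{(3R)-3-[(tert-butyldimethylsilyl)oxy]-3-methylpent-4-en-1-yl}-5-[(3R)-3,4-dibromo-4-methylpentyl]-5-methylcyclohex-2-en-1-one (C6 epimers)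
Conditions: Ph3PBr2, 2,6-lutidine (cat.), CH2Cl2, −20 to 0 °C
Reagents that add atoms: dibromotriphenylphosphorane, BrP(Br)(c1ccccc1)(c1ccccc1)c1ccccc1
Why: Epoxide-to-vic-dibromide conversion with triphenylphosphine dibromide: the phosphonium-activated oxirane is opened by bromide and the oxygen leaves as phosphine oxide, with C3 inverted once (S epoxide to R bromide) whichever carbon is attacked first, because the second substitution passes through the bridged bromonium ion.

Step 9
Reactants: 16 (the 3R vic-dibromide)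
Product: 17 tert-butyl{[(5R)-6-{(3R)-3-[(tert-butyldimethylsilyl)oxy]-3-methylpent-4-en-1-yl}-5-[(3R)-3,4-dibromo-4-methylpentyl]-5-methylcyclohexa-1,3-dien-1-yl]oxy}dimethylsilane (C6 epimers)
Conditions: TBSOTf, Et3N, CH2Cl2, 0 °C to rt
Reagents that add atoms: tert-butyldimethylsilyl trifluoromethanesulfonate (TBSOTf), CC(C)(C)[Si](C)(C)OS(=O)(=O)C(F)(F)F
Why: Soft enolisation of an enone with silyl triflate and amine; the α′-hydrogen at C9 is a methine flanked by the quaternary C10, and its removal would give an enol ether with severe allylic strain, so the linear dienol ether O–C8=C7–C6=C5 should form from the C5 hydrogens.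

Step 10
Reactants: 17 (the linear silyl dienol ether carrying the 3R vic-dibromide)
Product: 20 (1S,4aS,6R,8aR)-6-bromo-1-{(3R)-3-[(tert-butyldimethylsilyl)oxy]-3-methylpent-4-en-1-yl}-5,5,8a-trimethyl-4a,5,6,7,8,8a-hexahydronaphthalen-2(1H)-one, via bromonium ion 18 (not isolated), via enone epimer mixture 19 (not isolated)
Conditions: AgOTf, 2,6-di-tert-butyl-4-methylpyridine, CH2Cl2, −78 to −40 °C; then NaOMe, MeOH, −40 °C to rt
Reagents that add atoms: none
Why: Proposed new method: silver(I) pulls the tertiary bromide from the enantiopure vic-dibromide with anchimeric help from the C3 bromine, so a configurationally defined bromonium ion (no free Br+ reagent present) is opened at its tertiary carbon C4 by C5, the γ-carbon of the silyl dienol ether, anti to bromine, and loss of the silyl group returns the C8 enone. The closest known reaction types are the Lewis-acid SN1 alkylation of silyl enol ethers with tertiary halides, the γ-selective vinylogous Mukaiyama reaction and bromonium-induced cation–olefin cyclisation. Ring A closes in a 6-endo mode at the bromonium ion (both C3 and C4 end up in the ring), with the dienol C5=C6 bond exo to the new ring. C3 keeps the configuration installed in steps 7 and 8 because bromine only bridges and never leaves C3; C5 and C9 are not relied on kinetically but are set in the same flask by methoxide equilibration through the dienolate to the trans-fused, C9-equatorial enone; C10 is untouched. The step needs γ- over α-attack (secured by ring size, since C7 could only close an eight-membered ring), carbon over bromine attack (secured by the largely open tertiary cation character at C4), and ionisation of the tertiary bromide in preference to the tertiary allylic silyl ether (secured by the halophilic, non-oxophilic promoter).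

Step 11
Reactants: 20 (the trans-fused bromo enone)
Product: 21 (1S,4aS,6R,8aR)-6-bromo-1-{(3R)-3-[(tert-butyldimethylsilyl)oxy]-3-methylpent-4-en-1-yl}-5,5,8a-trimethyloctahydronaphthalen-2(1H)-one
Conditions: [(Ph3P)CuH]6, H2O, toluene, rt
Reagents that add atoms: none
Why: Copper hydride conjugate reduction (Stryker's reagent) is chemoselective for the enone over the vinyl group and the secondary bromide, and protonation of the enolate leaves the C9 chain equatorial.

Step 12
Reactants: 21 (the C8 ketone)
Product: 22 tert-butyl{[(3R)-5-[(1R,4aS,6R,8aS)-6-bromo-5,5,8a-trimethyl-2-methylidenedecahydronaphthalen-1-yl]-3-methylpent-1-en-3-yl]oxy}dimethylsilane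
Conditions: Ph3PCH3Br, KOtBu, toluene, rt to 80 °C
Reagents that add atoms: methyltriphenylphosphonium bromide, C[P+](c1ccccc1)(c1ccccc1)c1ccccc1.[Br-]
Why: Wittig methylenation of the hindered C8 ketone brings in C17; any epimerisation at C9 under the basic conditions returns to the equatorial isomer, and the equatorial C3 bromide has no anti-periplanar hydrogen for elimination.

Step 13
Reactants: 22 (the C8=C17 alkene)
Product: 23 tert-butyl{[(3R)-5-[(1S,2S,4aS,6R,8aR)-6-bromo-5,5,8a-trimethyloctahydro-1H-spiro[naphthalene-2,2'-oxiran]-1-yl]-3-methylpent-1-en-3-yl]oxy}dimethylsilane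
Conditions: mCPBA, NaHCO3, CH2Cl2, 0 °C
Reagents that add atoms: 3-chloroperoxybenzoic acid (mCPBA), OOC(=O)c1cccc(Cl)c1
Why: Peracid epoxidation should be faster at the 1,1-disubstituted C8=C17 bond than at the hindered, oxygen-deactivated vinyl group, and attack anti to the axial C20 methyl places the oxygen on the face required at C8 (8S).

Step 14
Reactants: 23 (the 8,17-epoxide)
Product: 24 (1S,2S,4aS,6R,8aR)-6-bromo-1-{(3R)-3-[(tert-butyldimethylsilyl)oxy]-3-methylpent-4-en-1-yl}-2,5,5,8a-tetramethyldecahydronaphthalen-2-ol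
Conditions: LiAlH4, THF, 0 °C; H2O/NaOH work-up
Reagents that add atoms: none
Why: Hydride opens the spiro-epoxide at the primary C17 to leave the tertiary C8 alcohol with C17 as methyl, while the equatorial neopentyl-type C3 bromide offers neither an SN2 nor an anti-periplanar E2 path and should survive at 0 °C.

Step 15
Reactants: 24 (the C13 silyl ether of the target)
Product: 25 (1S,2S,4aS,6R,8aR)-6-bromo-1-[(3R)-3-hydroxy-3-methylpent-4-en-1-yl]-2,5,5,8a-tetramethyldecahydronaphthalen-2-ol (target)
Conditions: TBAF, THF, 50 °C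
Reagents that add atoms: none
Why: Fluoride cleaves the tertiary silyl ether and frees the C13 allylic alcohol without affecting the other stereocentres.

**Compound list**
1 | 3-methylcyclohex-2-en-1-one | CC1=CC(=O)CCC1 | starting material
2 | 5-bromo-2-methylpent-2-ene | CC(C)=CCCBr | starting material
3 | (4-methylpent-3-en-1-yl)magnesium bromide | CC(C)=CCC[Mg]Br | intermediate
4 | bromomagnesium 3-methyl-3-(4-methylpent-3-en-1-yl)cyclohex-1-en-1-olate (quaternary carbon as in 5) | C=1[C@](C)(CCC=C(C)C)CCCC=1O[Mg]Br | intermediate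
5 | (S)-3-methyl-3-(4-methylpent-3-en-1-yl)cyclohexan-1-one | C1[C@](C)(CCC=C(C)C)CCCC1=O | intermediate
6 | trimethyl{[5-methyl-5-(4-methylpent-3-en-1-yl)cyclohex-1-en-1-yl]oxy}silane (quaternary carbon as in 5) | C1[C@](C)(CCC=C(C)C)CCC=C1O[Si](C)(C)C | intermediate
7 | (R)-5-methyl-5-(4-methylpent-3-en-1-yl)cyclohex-2-en-1-one | C1[C@](C)(CCC=C(C)C)CC=CC1=O | intermediate
8 | (R)-linalool | C=C[C@](C)(O)CCC=C(C)C | starting material
9 | (R)-tert-butyl[(3,7-dimethylocta-1,6-dien-3-yl)oxy]dimethylsilane | C=C[C@](C)(O[Si](C)(C)C(C)(C)C)CCC=C(C)C | intermediate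
10 | (R)-4-[(tert-butyldimethylsilyl)oxy]-4-methylhex-5-enal | C=C[C@](C)(O[Si](C)(C)C(C)(C)C)CCC=O | intermediate
11 | (R)-4-[(tert-butyldimethylsilyl)oxy]-4-methylhex-5-enoic acid | C=C[C@](C)(O[Si](C)(C)C(C)(C)C)CCC(=O)O | intermediate
12 | (R)-tert-butyl[(5-iodo-3-methylpent-1-en-3-yl)oxy]dimethylsilane | C=C[C@](C)(O[Si](C)(C)C(C)(C)C)CCI | intermediate
13 | lithium 3-methyl-3-(4-methylpent-3-en-1-yl)cyclohexa-1,5-dien-1-olate (α′-enolate of 7) | C=1[C@](C)(CCC=C(C)C)CC=CC=1O[Li] | intermediate
14 | (5R)-6-{(3R)-3-[(tert-butyldimethylsilyl)oxy]-3-methylpent-4-en-1-yl}-5-methyl-5-(4-methylpent-3-en-1-yl)cyclohex-2-en-1-one (C6 epimers) | C=C[C@](C)(O[Si](C)(C)C(C)(C)C)CCC1[C@](C)(CCC=C(C)C)CC=CC1=O | intermediate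
15 | (5R)-6-{(3R)-3-[(tert-butyldimethylsilyl)oxy]-3-methylpent-4-en-1-yl}-5-{2-[(2S)-3,3-dimethyloxiran-2-yl]ethyl}-5-methylcyclohex-2-en-1-one (C6 epimers) | C=C[C@](C)(O[Si](C)(C)C(C)(C)C)CCC1[C@](C)(CC[C@@H]2OC2(C)C)CC=CC1=O | intermediate
16 | (5R)-6-{(3R)-3-[(tert-butyldimethylsilyl)oxy]-3-methylpent-4-en-1-yl}-5-[(3R)-3,4-dibromo-4-methylpentyl]-5-methylcyclohex-2-en-1-one (C6 epimers) | C=C[C@](C)(O[Si](C)(C)C(C)(C)C)CCC1[C@](C)(CC[C@@H](Br)C(C)(C)Br)CC=CC1=O | intermediate
17 | tert-butyl{[(5R)-6-{(3R)-3-[(tert-butyldimethylsilyl)oxy]-3-methylpent-4-en-1-yl}-5-[(3R)-3,4-dibromo-4-methylpentyl]-5-methylcyclohexa-1,3-dien-1-yl]oxy}dimethylsilane (C6 epimers) | C=C[C@](C)(O[Si](C)(C)C(C)(C)C)CCC1[C@](C)(CC[C@@H](Br)C(C)(C)Br)C=CC=C1O[Si](C)(C)C(C)(C)C | intermediate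
18 | C3/C4-bridged bromonium ion derived from 17 (3R) | C=C[C@](C)(O[Si](C)(C)C(C)(C)C)CCC1[C@](C)(CC[C@H]2[Br+]C2(C)C)C=CC=C1O[Si](C)(C)C(C)(C)C | intermediate
19 | (6R,8aR)-6-bromo-1-{(3R)-3-[(tert-butyldimethylsilyl)oxy]-3-methylpent-4-en-1-yl}-5,5,8a-trimethyl-4a,5,6,7,8,8a-hexahydronaphthalen-2(1H)-one (mixture of C1 and C4a epimers) | C=C[C@](C)(O[Si](C)(C)C(C)(C)C)CCC1[C@]2(C)CC[C@@H](Br)C(C)(C)C2C=CC1=O | intermediate
20 | (1S,4aS,6R,8aR)-6-bromo-1-{(3R)-3-[(tert-butyldimethylsilyl)oxy]-3-methylpent-4-en-1-yl}-5,5,8a-trimethyl-4a,5,6,7,8,8a-hexahydronaphthalen-2(1H)-one | C=C[C@](C)(O[Si](C)(C)C(C)(C)C)CC[C@H]1[C@]2(C)CC[C@@H](Br)C(C)(C)[C@H]2C=CC1=O | intermediate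
21 | (1S,4aS,6R,8aR)-6-bromo-1-{(3R)-3-[(tert-butyldimethylsilyl)oxy]-3-methylpent-4-en-1-yl}-5,5,8a-trimethyloctahydronaphthalen-2(1H)-one | C=C[C@](C)(O[Si](C)(C)C(C)(C)C)CC[C@H]1[C@]2(C)CC[C@@H](Br)C(C)(C)[C@H]2CCC1=O | intermediate
22 | tert-butyl{[(3R)-5-[(1R,4aS,6R,8aS)-6-bromo-5,5,8a-trimethyl-2-methylidenedecahydronaphthalen-1-yl]-3-methylpent-1-en-3-yl]oxy}dimethylsilane | C=C[C@](C)(O[Si](C)(C)C(C)(C)C)CC[C@H]1[C@]2(C)CC[C@@H](Br)C(C)(C)[C@H]2CCC1=C | intermediate
23 | tert-butyl{[(3R)-5-[(1S,2S,4aS,6R,8aR)-6-bromo-5,5,8a-trimethyloctahydro-1H-spiro[naphthalene-2,2'-oxiran]-1-yl]-3-methylpent-1-en-3-yl]oxy}dimethylsilane | C=C[C@](C)(O[Si](C)(C)C(C)(C)C)CC[C@H]1[C@]2(C)CC[C@@H](Br)C(C)(C)[C@H]2CC[C@@]1(O3)C3 | intermediate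
24 | (1S,2S,4aS,6R,8aR)-6-bromo-1-{(3R)-3-[(tert-butyldimethylsilyl)oxy]-3-methylpent-4-en-1-yl}-2,5,5,8a-tetramethyldecahydronaphthalen-2-ol | C=C[C@](C)(O[Si](C)(C)C(C)(C)C)CC[C@H]1[C@]2(C)CC[C@@H](Br)C(C)(C)[C@H]2CC[C@]1(C)O | intermediate
25 | (1S,2S,4aS,6R,8aR)-6-bromo-1-[(3R)-3-hydroxy-3-methylpent-4-en-1-yl]-2,5,5,8a-tetramethyldecahydronaphthalen-2-ol | C=C[C@](C)(O)CC[C@H]1[C@]2(C)CC[C@@H](Br)C(C)(C)[C@H]2CC[C@]1(C)O | target

**Summary**
Total step count: 15. Longest linear sequence: 13 steps (8 to 25, steps 3–15).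

**Steps most likely to fail**

Step 10 (Proposed new method). The electron-rich dienol ether may take bromine from the bromonium ion (halophilic attack) instead of attacking C4, or the cation may eliminate to an allylic bromide. Ring closure may also be slow, because the required C3/C10 pairing cannot pass through the lowest-energy chair, cis-fused transition state, and the γ-epimerisation at C5 may stall. The fallback uses known chemistry and sets out from 14. Soft enolisation (TBSOTf, Et3N) would give the linear tert-butyldimethylsilyl dienol ether of 14 F1. The mercury(II) triflate–N,N-dimethylaniline complex (MeNO2, −20 °C), followed by aqueous KBr, would close ring A by mercurinium-induced cyclisation to the C3-bromomercurio enone F2, obtained as a mixture at C3, C5 and C9. Brominative demercuration (Br2, LiBr, pyridine, 0 °C) passes through the C3 radical, which should take bromine mainly from the equatorial side. NaOMe/MeOH equilibration would then bring the material back to the route at 20, with the C3 epimer removed by chromatography. Reagent control at C3 is given up in this fallback.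

Step 9. Enolisation may occur towards C9 and give the cross-conjugated dienol ether, which would later close the ring through the wrong carbon; the tertiary bromide may also be lost by amine-induced elimination. The fallback sets out from 16 and replaces the silyl dienol ether by an enamine. Pyrrolidine with Ti(OiPr)4 in THF at rt should give the linear pyrrolidine dienamine F3, since for cyclohexenones the linear dienamine is the thermodynamic isomer and the cross-conjugated one would suffer strong allylic strain at C9. Silver triflate ionisation as in step 10, hydrolysis of the iminium ion with aqueous acetate buffer (giving 19) and NaOMe/MeOH equilibration would return the sequence to 20.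

Step 6. C-alkylation of the hindered α′-enolate by the unactivated primary iodide may be sluggish, with proton transfer between enolate and product and elimination of the iodide competing. The fallback sets out from 7 and uses a more nucleophilic azaenolate. Condensation with 1,1-dimethylhydrazine (cat. AcOH, EtOH, reflux) would give the N,N-dimethylhydrazone of 7 F4. α′-Deprotonation with LDA (THF, 0 °C) and reaction with 12 would give the α′-alkylated hydrazone F5. Hydrolysis (CuCl2, THF/H2O, pH 7) would return the sequence to 14.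

Further compounds
F1 | step 10 | tert-butyl{[(5R)-6-{(3R)-3-[(tert-butyldimethylsilyl)oxy]-3-methylpent-4-en-1-yl}-5-methyl-5-(4-methylpent-3-en-1-yl)cyclohexa-1,3-dien-1-yl]oxy}dimethylsilane | C=C[C@](C)(O[Si](C)(C)C(C)(C)C)CCC1[C@](C)(CCC=C(C)C)C=CC=C1O[Si](C)(C)C(C)(C)C
F2 | step 10 | (8aR)-6-(bromomercurio)-1-{(3R)-3-[(tert-butyldimethylsilyl)oxy]-3-methylpent-4-en-1-yl}-5,5,8a-trimethyl-4a,5,6,7,8,8a-hexahydronaphthalen-2(1H)-one (mixture at C1, C4a and C6) | C=C[C@](C)(O[Si](C)(C)C(C)(C)C)CCC1[C@]2(C)CCC([Hg]Br)C(C)(C)C2C=CC1=O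
F3 | step 9 | 1-[(5R)-6-{(3R)-3-[(tert-butyldimethylsilyl)oxy]-3-methylpent-4-en-1-yl}-5-[(3R)-3,4-dibromo-4-methylpentyl]-5-methylcyclohexa-1,3-dien-1-yl]pyrrolidine | C=C[C@](C)(O[Si](C)(C)C(C)(C)C)CCC1[C@](C)(CC[C@@H](Br)C(C)(C)Br)C=CC=C1N1CCCC1
F4 | step 6 | 1,1-dimethyl-2-[(5R)-5-methyl-5-(4-methylpent-3-en-1-yl)cyclohex-2-en-1-ylidene]hydrazine | C1[C@](C)(CCC=C(C)C)CC=CC1=NN(C)C
F5 | step 6 | 2-[(5R)-6-{(3R)-3-[(tert-butyldimethylsilyl)oxy]-3-methylpent-4-en-1-yl}-5-methyl-5-(4-methylpent-3-en-1-yl)cyclohex-2-en-1-ylidene]-1,1-dimethylhydrazine | C=C[C@](C)(O[Si](C)(C)C(C)(C)C)CCC1[C@](C)(CCC=C(C)C)CC=CC1=NN(C)C
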